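**Assumption:** the (S)-SEGPHOS–iridium catalyst in Step 5 is taken to give the (3S,4R) lactone by analogy with ordinary aldehydes; if the opposite sense is found, the (R)-ligand is used and nothing else changes.

## Retrosynthetic overview

1. Target ← one global hydrogenolysis of a tribenzylated aldol adduct (removes three benzyl groups and one benzylic OH).
2. C3 quaternary carbinol ← aldol of an α-benzyloxy lactone enolate with O-benzylvanillin, anti to the C4 benzyl group (this places the C3 oxygen cis to the C4 benzyl).
3. C4–CH2–Ar bond ← Pd-catalysed Negishi coupling of a lactone-CH2ZnI with the aryl bromide.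
4. Lactone ring (the only ring, formed first) and the C3–C4 (lignan 8–8′) bond ← Ir-catalysed asymmetric (hydroxymethyl)allylation of ethyl glyoxylate with vinyl ethylene carbonate, then lactonisation.
5. Both aryl units ← catechol via guaiacol and 4-bromoguaiacol.

## Route

**Step 1**
Reactants: 1, catechol (benzene-1,2-diol)
Product: 2, guaiacol (2-methoxyphenol)
Conditions: MeI (1.0 equiv), K2CO3, acetone, reflux
Reagents that add atoms: iodomethane, CI
Why: Williamson mono-O-methylation; leftover catechol and veratrole are removed by aqueous base extraction.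

**Step 2**
Reactants: 2, guaiacol
Product: 3, 4-bromo-2-methoxyphenol
Conditions: NBS, MeCN, 0 °C → rt
Reagents that add atoms: N-bromosuccinimide, O=C1CCC(=O)N1Br
Why: electrophilic aromatic bromination para to the free OH, the stronger director.

**Step 3**
Reactants: 3, 4-bromo-2-methoxyphenol
Product: 4, 1-(benzyloxy)-4-bromo-2-methoxybenzene
Conditions: BnBr, K2CO3, DMF, rt
Reagents that add atoms: benzyl bromide, BrCc1ccccc1
Why: Williamson etherification to protect the phenol for the organometallic steps.

**Step 4**
Reactants: 4, 1-(benzyloxy)-4-bromo-2-methoxybenzene (part of the batch)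
Product: 5, 4-(benzyloxy)-3-methoxybenzaldehyde
Conditions: n-BuLi, THF, −78 °C; DMF; aq NH4Cl
Reagents that add atoms: N,N-dimethylformamide, CN(C)C=O
Why: Br–Li exchange followed by Bouveault formylation.

**Step 5**
Reactants: 6, ethyl glyoxylate; 7, 4-vinyl-1,3-dioxolan-2-one (racemic vinyl ethylene carbonate)
Product: 8, (3S,4R)-3-hydroxy-4-vinyloxolan-2-one (trans lactone)
Conditions: [Ir(cod)Cl]2 (2.5 mol %), (S)-SEGPHOS (5 mol %), 4-cyano-3-nitrobenzoic acid (10 mol %), K3PO4 (5 mol %), i-PrOH (2 equiv), THF, 60 °C, slow addition of 6; then PPTS, PhMe, 50 °C; trans isomer purified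
Reagents that add atoms: none (i-PrOH supplies hydrogen only; CO2 and EtOH are lost)
Why: Proposed new method: a glyoxylate ester as the carbonyl partner in Ir-catalysed transfer-hydrogenative (hydroxymethyl)allylation with in situ lactonisation. The cyclometallated Ir(III)–SEGPHOS π-allyl, formed from 7 by ionisation and decarboxylation, adds as its (E)-σ-allyl through a closed chair transition state to the highly electrophilic glyoxylate C=O. This gives the anti adduct, with the ligand choosing the face and so setting C4 (R) and C3 (S). i-PrOH turns over the Ir alkoxide, and the primary alkoxide closes onto the ester to give the trans γ-lactone. Closest known reaction: Krische Ir-catalysed anti-(hydroxymethyl)allylation of aryl and alkyl aldehydes with vinyl ethylene carbonate.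

**Step 6**
Reactants: 8, (3S,4R)-3-hydroxy-4-vinyloxolan-2-one
Product: 9, (3S,4R)-3-(benzyloxy)-4-vinyloxolan-2-one
Conditions: BnOC(=NH)CCl3, TfOH (5 mol %), CH2Cl2/cyclohexane, 0 °C → rt
Reagents that add atoms: benzyl 2,2,2-trichloroacetimidate, N=C(OCc1ccccc1)C(Cl)(Cl)Cl
Why: acid-catalysed imidate O-benzylation; avoiding base prevents C3 epimerisation and alkene migration.

**Step 7**
Reactants: 9, (3S,4R)-3-(benzyloxy)-4-vinyloxolan-2-one
Product: 10, (3S,4R)-3-(benzyloxy)-4-(hydroxymethyl)oxolan-2-one
Conditions: O3, CH2Cl2/MeOH, −78 °C (Sudan III end point); NaBH4, −78 → −30 °C; AcOH quench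
Reagents that add atoms: ozone, [O-][O+]=O
Why: ozonolysis of the vinyl group with in situ hydride reduction of the aldehyde; C4 is untouched. Any acyl migration to the other CH2O arm gives the cis diastereomer, which is separable, so ee is not eroded.

**Step 8**
Reactants: 10, (3S,4R)-3-(benzyloxy)-4-(hydroxymethyl)oxolan-2-one
Product: 11, (3S,4R)-3-(benzyloxy)-4-(iodomethyl)oxolan-2-one
Conditions: I2, PPh3, imidazole, CH2Cl2, 0 °C
Reagents that add atoms: iodine, II
Why: Appel iodination of the primary alcohol; this also removes the acyl-migration pathway.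

**Step 9**
Reactants: 11, (3S,4R)-3-(benzyloxy)-4-(iodomethyl)oxolan-2-one; 4, 1-(benzyloxy)-4-bromo-2-methoxybenzene
Product: 12, (3S,4R)-3-(benzyloxy)-4-[(4-(benzyloxy)-3-methoxyphenyl)methyl]oxolan-2-one
Conditions: Zn dust (TMSCl/BrCH2CH2Br-activated), DMA, 35 °C; then 4, Pd2(dba)3 (2 mol %), SPhos (8 mol %), THF/DMA, 50 °C
Reagents that add atoms: none
Why: Negishi C(sp3)–C(sp2) coupling; the primary alkylzinc has no β-leaving group and is too weakly basic to touch the lactone α-H, so C3 and C4 are unchanged.

**Step 10**
Reactants: 12, the lactone from Step 9; 5, 4-(benzyloxy)-3-methoxybenzaldehyde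
Product: 13, (3S,4R)-3-(benzyloxy)-3-[(4-(benzyloxy)-3-methoxyphenyl)(hydroxy)methyl]-4-[(4-(benzyloxy)-3-methoxyphenyl)methyl]oxolan-2-one (both carbinol epimers)
Conditions: LDA, THF, −78 °C; then 5, −78 °C; AcOH quench at −78 °C
Reagents that add atoms: none
Why: lithium enolate aldol; the aldehyde attacks the planar α-benzyloxy enolate anti to the C4 benzyl group. The new C3–C bond is therefore trans to the C4 benzyl and the C3 oxygen is cis to it. The carbinol centre is removed in Step 11.

**Step 11**
Reactants: 13, the aldol adduct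
Product: 14, (+)-nortrachelogenin, (3R,4R)-3-hydroxy-3,4-bis[(4-hydroxy-3-methoxyphenyl)methyl]oxolan-2-one
Conditions: H2 (3 atm), Pd(OH)2/C, EtOAc/AcOH (10:1), rt
Reagents that add atoms: none
Why: hydrogenolysis of two aryl benzyl ethers, the tertiary benzyl ether and the p-oxygenated benzylic C–OH (as in the hydroxymatairesinol → matairesinol reduction). No ring stereocentre is touched; the C3 descriptor changes from S to R only because CH(OH)Ar becomes CH2Ar.

## Compound list

1 | catechol (benzene-1,2-diol) | Oc1ccccc1O | starting material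
2 | guaiacol (2-methoxyphenol) | COc1ccccc1O | intermediate
3 | 4-bromo-2-methoxyphenol | COc1cc(Br)ccc1O | intermediate
4 | 1-(benzyloxy)-4-bromo-2-methoxybenzene | COc1cc(Br)ccc1OCc1ccccc1 | intermediate
5 | 4-(benzyloxy)-3-methoxybenzaldehyde | COc1cc(C=O)ccc1OCc1ccccc1 | intermediate
6 | ethyl glyoxylate | CCOC(=O)C=O | starting material
7 | 4-vinyl-1,3-dioxolan-2-one (racemic) | C=CC1COC(=O)O1 | starting material
8 | (3S,4R)-3-hydroxy-4-vinyloxolan-2-one | C=C[C@@H]1COC(=O)[C@H]1O | intermediate
9 | (3S,4R)-3-(benzyloxy)-4-vinyloxolan-2-one | C=C[C@@H]1COC(=O)[C@H]1OCc1ccccc1 | intermediate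
10 | (3S,4R)-3-(benzyloxy)-4-(hydroxymethyl)oxolan-2-one | OC[C@@H]1COC(=O)[C@H]1OCc1ccccc1 | intermediate
11 | (3S,4R)-3-(benzyloxy)-4-(iodomethyl)oxolan-2-one | IC[C@@H]1COC(=O)[C@H]1OCc1ccccc1 | intermediate
12 | (3S,4R)-3-(benzyloxy)-4-[(4-(benzyloxy)-3-methoxyphenyl)methyl]oxolan-2-one | COc1cc(C[C@@H]2COC(=O)[C@H]2OCc2ccccc2)ccc1OCc1ccccc1 | intermediate
13 | (3S,4R)-3-(benzyloxy)-3-[(4-(benzyloxy)-3-methoxyphenyl)(hydroxy)methyl]-4-[(4-(benzyloxy)-3-methoxyphenyl)methyl]oxolan-2-one (carbinol epimers) | COc1cc(C[C@@H]2COC(=O)[C@@]2(OCc2ccccc2)C(O)c2ccc(OCc3ccccc3)c(OC)c2)ccc1OCc1ccccc1 | intermediate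
14 | (+)-nortrachelogenin, (3R,4R) | COc1cc(C[C@@H]2COC(=O)[C@@]2(O)Cc2ccc(O)c(OC)c2)ccc1O | target

## Summary

Total steps: 11.
Longest linear sequence: 7 (Steps 5–11). The aryl branches give 6 (Steps 1–3, 9–11 or Steps 1–4, 10–11).

Steps most likely to fail:

1. **Step 5 (proposed new Ir coupling).** Glyoxylate may be reduced rather than allylated, or give low ee.
2. **Step 7 (ozonolysis/reduction).** Risks are benzyl ether oxidation, elimination at the aldehyde stage, and acyl migration in the hydroxymethyl lactone. Fallback: stop at the aldehyde (Me2S work-up) and add the non-basic aryltitanium ArTi(Oi-Pr)3 made from 4. Silylate the resulting benzylic alcohol and remove that oxygen in the final hydrogenolysis. This replaces the alcohol → iodide → Negishi sequence with carbonyl addition.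
3. **Step 10 (aldol to the quaternary centre).** Risks are retro-aldol and incomplete facial control. Fallback: reduce 5 (NaBH4) and brominate (PBr3) to 4-(benzyloxy)-3-methoxybenzyl bromide, then alkylate the enolate of 12 (LiHMDS, THF/DMPU, −78 °C). This gives the tribenzyl ether of the target directly, so the last step is a simple debenzylation.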